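## The problem

Compound 19 is a biflavanoid. Its upper unit is a 3-deoxyflavan (ring A fused to pyran ring C, ring B on C2), bonded through C4 to C8' of ring D of (+)-catechin. Two of the four stereocentres (C2' and C3' of the lower unit) come with catechin. The other two, C2 and C4 of ring C, must be made, and they are cis (2S,4S), with rings B and D both equatorial. Ring C has no oxygen on C3, so nothing next to C4 can steer a bond formed there. The obvious union of a flavan-4-yl cation with the nucleophilic C8' of catechin brings ring D in axially, trans to ring B. The cis isomer is therefore best reached when the C4 hydrogen arrives last, under the control of C2. The remote catechin centres cannot control the upper unit, so C2 needs a reagent-controlled step. The free phenols of rings A, B, D and the lower catechol oxidise easily, and the benzylic C2–O1 ether and the C4–C8' bond are acid-labile, so all nine hydroxyl groups are carried as benzyl ethers to the end. The feature that opens the chosen route is that C4 is bonded to two aryl carbons (C4a of ring A, C8' of ring D) and can be a diaryl ketone carbon, while its neighbour C3 is a plain methylene beside the C2 ether centre and can carry iodide. These are two electrophilic carbons that a one-electron reductant can join.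

## Retrosynthesis

**19 back to 17 (nine O–benzyl bonds, then C4–H).** Hydrogenolysis of 18 frees 19 under neutral conditions. In 18 the C4–H bond is cut to give tertiary alcohol 17. This cut is preferred to the C4–C8' cut of a cation/arene coupling, which would deliver ring D trans to ring B. The forward step must ionise 17 and deliver hydride to the C4 cation on the face trans to ring B, without opening the C2–O1 bond.

**17 back to 16 (C3–C4).** Cutting C3–C4 turns ring C into an open ether chain and C4 into a diaryl ketone, giving iodo ketone 16. Compared with cutting C4–C8' at this stage (aryl-metal addition to an enolisable flavanone), this cut forms the hindered diaryl junction earlier, on an aldehyde. Ring C is six-membered only if the iodide sits on the carbon directly bonded to C2, so the side chain of 16 is a 2-iodo-1-arylethoxy group built from a two-carbon acyl unit. The forward reaction must join C3 and C4 reductively without expelling the O1 aryloxide from a C3 carbanion. The design answer is that the diaryl ketone is reduced before the iodide.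

**16 back to 12 and 13 (C–I, then C4–C8').** Iodide 16 comes from chloride 15 by halide exchange, because an iodide would not survive an aryllithium. Ketone 15 comes from diarylmethanol 14 by oxidation. Cutting the C4–C8' bond of 14 gives aldehyde 12 and aryllithium 13. Addition to an aldehyde is chosen over acylation because both partners are flanked by two ortho oxygens. The step must tolerate a primary chloride and a benzylic aryl ether at low temperature.

**13 back to 1.** Aryllithium 13 comes from bromide 4 by bromine–lithium exchange. Bromide 4 comes from (+)-catechin 1 through tetrabenzyl ether 2, regioselective bromination at C8 to 3, and benzylation of the C3 hydroxyl. The two lower stereocentres are bought, not made.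

**12 back to 6 and 11 (O1–C2).** The aryl ether bond is cut at the benzylic carbon, giving phenol 6 and (S)-chlorohydrin 11, to be joined with inversion. A chloride is carried here, not a bromide or iodide, because it does not act as a neighbouring group and is inert to phosphine and to 13. The forward reaction must be a clean SN2 displacement at a benzylic carbon bearing an electron-rich aryl group.

**11 back to 7 and 8, and 6 back to 5.** The carbinol C–H bond of 11 is cut to give chloroketone 10, which allows a catalyst-controlled ketone reduction. The aryl–acyl bond of 10 is cut to give bromide 7 (through Grignard reagent 9) and chloroacetyl Weinreb amide 8. Phenol 6 is the 4,6-dibenzyl ether of commercial aldehyde 5.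

## Roads not taken

**Alternative 1:** Ring A itself is cut, at the bonds from C5 and C8a to C6 and C8. Malonate diester A2 is dimethyl malonate whose central carbon carries C4 with ring D and the C3–C2 chain, with C2 as a silyl ether of the configuration opposite to the final one. With dimethyl 3-oxopentanedioate A3 and Mg(OMe)2 in hot methanol, it would undergo Claisen then Dieckmann condensation and aromatise to ring A diester A1. Ester removal and closure of O1–C2 with inversion would follow.
- Merits: C4 is already a defined C–H stereocentre on an open chain, so the 2,4-cis relation does not depend on a late hydride delivery. The two phenols flanking C4a are equivalent, so ring C closure has no regiochemical problem. No hindered diaryl junction has to be forced.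
- Weak points: the double acylation must occur at a malonate carrying a fully substituted benzylic substituent. A1 is an air-sensitive triol that needs decarboxylation and reprotection. A2 needs its own asymmetric synthesis of two stereocentres that catechin cannot control.
- Comparison: in stereochemical logic at C4 this road is at least as good as the chosen one. The chosen plan sets against it a bought ring A, a much shorter sequence and standard reactions at every stage.

**Alternative 2:** The cut is at C4–C4a and O1–C2. 3,5-Bis(benzyloxy)phenol A6 would add through its ortho carbon to the β-carbon of enone A5, a chalcone in which ring D is the β-aryl group and ring B the acyl aryl group. The phenol oxygen would then condense with the ketone to give 4H-chromene A4, with C4 set by a chiral acid. Hydrogenation from the face opposite ring D would set C2 cis and could remove the benzyl ethers in the same operation.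
- Merits: this is the most convergent road, with two bonds and ring C formed in one step, and probably the fewest steps.
- Weak points: the β-carbon of A5 is deactivated and shielded by the doubly ortho-substituted ring D. The catalyst must impose C4 in the presence of the catechin centres, on a substrate pairing without close asymmetric precedent. A6 can also react at the carbon between its two ether groups, which cannot cyclise. A4 is an acid-sensitive enol ether that can lose hydride from C4 to give a flavylium salt.
- Comparison: if its key step worked with control, this road would be shorter and better. The chosen plan sets against it that each stereocentre comes from the chiral pool, a well-understood ketone reduction or substrate-controlled hydride delivery, and that C4 is built as a planar carbonyl carbon, where hindrance matters least.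

**Alternative 3:** The cut is at O1–C2 and C2–C3. Diarylethylene phenol A8 would condense with 3,4-bis(benzyloxy)benzaldehyde A9 under a confined chiral Brønsted acid to an oxocarbenium ion. The terminal alkene carbon would attack it, and proton loss from C3 would give flav-3-ene A7 with C2 set by the catalyst. Hydrogenation from the face opposite ring B would then set C4 cis and deprotect.
- Merits: two bonds form in the key step, C2 comes from a commercial aldehyde, and it avoids both a substitution at an ionisable benzylic carbon and stoichiometric SmI2 with HMPA.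
- Weak points: the oxocarbenium ion from an electron-rich aldehyde is weakly electrophilic. The alkene of A8 is twisted by four ortho substituents. The 2-aryl-2H-chromene product can re-ionise at C2–O1 under the same acid and lose its configuration. This asymmetric closure is not established for such substrates.
- Comparison: on paper it is shorter, and its final hydrogenation is the same device the chosen plan keeps in reserve for C4. The chosen plan sets against it a C2 centre fixed early on a small ketone by a standard reduction and carried through neutral or basic steps until one brief acid step.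

Key step: step 11

Remark: compounds 7 and 8 are taken to be commercial. The configuration drawn at C4 of 17 is the expected one and is not relied upon, since step 12 erases it. "Penta-O-benzylcatechin-8-yl" means the (2R,3S)-3,5,7-tris(benzyloxy)-2-[3,4-bis(benzyloxy)phenyl]chroman-8-yl group.

## Steps

Step 1
Reactants: 1 (+)-catechin
Product: 2 5,7,3',4'-tetra-O-benzyl-(+)-catechin, (2R,3S)-5,7-bis(benzyloxy)-2-[3,4-bis(benzyloxy)phenyl]chroman-3-ol
Conditions: BnBr (4.4 equiv), K2CO3, DMF, 0 °C → rt
Reagents that add atoms: benzyl bromide, BrCc1ccccc1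
Why: Williamson etherification; carbonate deprotonates only the four phenols, so the secondary C3 hydroxyl stays free, and the mild base should leave C2 unchanged.

Step 2
Reactants: 2 5,7,3',4'-tetra-O-benzyl-(+)-catechin
Product: 3 8-bromo-5,7,3',4'-tetra-O-benzylcatechin, (2R,3S)-5,7-bis(benzyloxy)-2-[3,4-bis(benzyloxy)phenyl]-8-bromochroman-3-ol
Conditions: NBS (1.0 equiv), CH2Cl2, −78 °C → rt
Reagents that add atoms: N-bromosuccinimide, O=C1CCC(=O)N1Br
Why: Electrophilic aromatic bromination; the phloroglucinol-type ring is far more electron-rich than the catechol ring, and in 5,7-di-O-benzyl flavan-3-ols C8 is attacked in preference to C6.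

Step 3
Reactants: 3 8-bromo-5,7,3',4'-tetra-O-benzylcatechin
Product: 4 8-bromo-3,5,7,3',4'-penta-O-benzylcatechin, (2R,3S)-3,5,7-tris(benzyloxy)-2-[3,4-bis(benzyloxy)phenyl]-8-bromochromane
Conditions: NaH, BnBr, Bu4NI (cat.), DMF, 0 °C → rt
Reagents that add atoms: benzyl bromide, BrCc1ccccc1
Why: Williamson etherification of the secondary alkoxide; the aryl bromide and benzyl ethers are inert to NaH, and the C3 oxygen must be capped before the lithiation of step 8.

Step 4
Reactants: 5 2,4,6-trihydroxybenzaldehyde
Product: 6 4,6-bis(benzyloxy)-2-hydroxybenzaldehyde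
Conditions: BnBr (2.05 equiv), K2CO3, DMF, rt
Reagents that add atoms: benzyl bromide, BrCc1ccccc1
Why: Regioselective Williamson etherification; the hydroxyl para to the aldehyde is the most acidic, and once one ortho hydroxyl is benzylated the other is held in a hydrogen bond to the carbonyl and resists alkylation.

Step 5
Reactants: 7 4-bromo-1,2-bis(benzyloxy)benzene; 8 2-chloro-N-methoxy-N-methylacetamide
Product: 10 1-[3,4-bis(benzyloxy)phenyl]-2-chloroethanone, via arylmagnesium bromide 9 (not isolated)
Conditions: Mg, THF, 45 °C; then 8, THF, −10 °C → 0 °C; 1 M HCl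
Reagents that add atoms: none
Why: Weinreb ketone synthesis; the chelated tetrahedral adduct stops at the ketone and the α-chlorine survives at or below 0 °C; the two carbons of 8 become C2 and C3 of ring C.

Step 6
Reactants: 10 1-[3,4-bis(benzyloxy)phenyl]-2-chloroethanone
Product: 11 (S)-1-[3,4-bis(benzyloxy)phenyl]-2-chloroethanol
Conditions: (S)-2-methyl-CBS-oxazaborolidine (10 mol%), BH3·SMe2, THF, 0 °C; MeOH
Reagents that add atoms: none
Why: Corey–Bakshi–Shibata reduction; aryl acts as the large and chloromethyl as the small group, so the (S)-catalyst should give the (S)-chlorohydrin, which creates the future C2 centre with the configuration needed for inversion in step 7.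

Step 7
Reactants: 6 4,6-bis(benzyloxy)-2-hydroxybenzaldehyde; 11 (S)-1-[3,4-bis(benzyloxy)phenyl]-2-chloroethanol
Product: 12 4,6-bis(benzyloxy)-2-{(1R)-1-[3,4-bis(benzyloxy)phenyl]-2-chloroethoxy}benzaldehyde
Conditions: PPh3, DIAD, toluene, 0 °C → rt
Reagents that add atoms: none
Why: Mitsunobu etherification; the acidic phenol of 6 displaces the alkoxyphosphonium group with inversion to give the (R)-ether, which is the C2 configuration of the target, and the β-chlorine disfavours benzylic ionisation and does not take part as a neighbouring group.

Step 8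
Reactants: 4 8-bromo-3,5,7,3',4'-penta-O-benzylcatechin; 12 4,6-bis(benzyloxy)-2-{(1R)-1-[3,4-bis(benzyloxy)phenyl]-2-chloroethoxy}benzaldehyde
Product: 14 {4,6-bis(benzyloxy)-2-[(1R)-1-(3,4-bis(benzyloxy)phenyl)-2-chloroethoxy]phenyl}(penta-O-benzylcatechin-8-yl)methanol (both carbinol epimers), via 8-lithio-penta-O-benzylcatechin 13 (not isolated)
Conditions: t-BuLi (2.0 equiv), THF, −78 °C; then 12, −78 °C; aq. NH4Cl
Reagents that add atoms: none
Why: Bromine–lithium exchange followed by 1,2-addition of the aryllithium to the aldehyde; at −78 °C the primary chloride and the benzylic aryl ether are inert, and the uncontrolled carbinol centre is removed in step 9.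

Step 9
Reactants: 14 diarylmethanol
Product: 15 {4,6-bis(benzyloxy)-2-[(1R)-1-(3,4-bis(benzyloxy)phenyl)-2-chloroethoxy]phenyl}(penta-O-benzylcatechin-8-yl)methanone
Conditions: Dess–Martin periodinane, NaHCO3, CH2Cl2, 0 °C → rt
Reagents that add atoms: none
Why: Dess–Martin oxidation under buffered conditions, which should avoid ionising the very electron-rich diarylmethanol; both carbinol epimers give the same ketone.

Step 10
Reactants: 15 chloro ketone
Product: 16 {4,6-bis(benzyloxy)-2-[(1R)-1-(3,4-bis(benzyloxy)phenyl)-2-iodoethoxy]phenyl}(penta-O-benzylcatechin-8-yl)methanone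
Conditions: NaI (10 equiv), 2-butanone, 80 °C, dark
Reagents that add atoms: sodium iodide, [Na+].[I-]
Why: Finkelstein exchange driven by precipitation of NaCl; the iodide is installed only after the organolithium step, and the SN2 event at C3 does not involve C2.

Step 11
Reactants: 16 iodo ketone
Product: 17 (2S,4R)-5,7-bis(benzyloxy)-2-[3,4-bis(benzyloxy)phenyl]-4-(penta-O-benzylcatechin-8-yl)chroman-4-ol
Conditions: SmI2 (2.5 equiv, 0.1 M in THF) premixed with HMPA (10 equiv), added dropwise to 16 in THF, −78 °C → 0 °C; aq. NaHCO3
Reagents that add atoms: none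
Why: Samarium Barbier-type ketyl–halide cyclisation, the closest known reaction type being the SmI2/HMPA-mediated intramolecular coupling of iodo ketones to cyclic tertiary alcohols. With the reductant added slowly at −78 °C the first electron goes to the diaryl ketone, the most easily reduced site, giving a trivalent-samarium ketyl that four ortho oxygen substituents keep from dimerising; the second electron cleaves the C3–I bond and the C3 radical combines with the ketyl carbon C4 in the same molecule (displacement of iodide by the doubly reduced carbonyl carbon leads to the same bond), and work-up protonates the alkoxide. Ring C closes in the 6-exo mode, C3 bonding to the carbonyl carbon with the C–O bond outside the new ring. The new stereocentre C4 is set under the control of C2 through a chair transition state with ring B equatorial, which should place ring D cis to ring B (4R); this outcome is not needed, because step 12 makes C4 planar again. The selectivity the step needs is chemoselectivity: C–C coupling must beat β-elimination of the O1 aryloxide from a C3 carbanion and simple reduction of either function. The substrate secures this through the large gap in reducibility between diaryl ketone and primary iodide, so that the ketyl is in place before any reactive species exists at C3, and the conditions support it by keeping divalent samarium low (no fast second reduction of the C3 radical) and by omitting a proton source. C2 is not touched, and the benzyl and aryl ethers are inert to SmI2/HMPA at this temperature.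

Step 12
Reactants: 17 tertiary alcohol
Product: 18 (2S,4S)-5,7-bis(benzyloxy)-2-[3,4-bis(benzyloxy)phenyl]-4-(penta-O-benzylcatechin-8-yl)chromane (nona-O-benzyl ether of the target)
Conditions: Et3SiH (5 equiv), CF3CO2H (10 equiv), CH2Cl2, −40 °C → 0 °C
Reagents that add atoms: none
Why: Ionic hydrogenation; acid ionises the tertiary alcohol to a C4 cation stabilised by rings A and D, and Et3SiH should deliver hydride along the axial trajectory of the half-chair with ring B equatorial, trans to ring B, so that ring D ends equatorial and cis to ring B (4S); any alkene formed by proton loss from C3 is reprotonated to the same cation.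

Step 13
Reactants: 18 nona-O-benzyl ether
Product: 19 (2R,3S)-2-(3,4-dihydroxyphenyl)-8-[(2S,4S)-2-(3,4-dihydroxyphenyl)-5,7-dihydroxychroman-4-yl]chromane-3,5,7-triol (target)
Conditions: H2 (1 atm), Pd(OH)2/C, THF–MeOH, rt
Reagents that add atoms: none
Why: Catalytic hydrogenolysis of the nine benzyl ethers under neutral conditions, the usual last step for perbenzylated oligoflavans; no stereocentre is affected.

## Compound list

1 | (+)-catechin | Oc1cc(O)c2c(c1)O[C@H](c1ccc(O)c(O)c1)[C@@H](O)C2 | starting material
2 | 5,7,3',4'-tetra-O-benzyl-(+)-catechin | c1ccccc1COc1cc(OCc2ccccc2)c2c(c1)O[C@H](c1ccc(OCc3ccccc3)c(OCc3ccccc3)c1)[C@@H](O)C2 | intermediate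
3 | 8-bromo-5,7,3',4'-tetra-O-benzylcatechin | c1ccccc1COc1cc(OCc2ccccc2)c2c(c1Br)O[C@H](c1ccc(OCc3ccccc3)c(OCc3ccccc3)c1)[C@@H](O)C2 | intermediate
4 | 8-bromo-3,5,7,3',4'-penta-O-benzylcatechin | c1ccccc1COc1cc(OCc2ccccc2)c2c(c1Br)O[C@H](c1ccc(OCc3ccccc3)c(OCc3ccccc3)c1)[C@@H](OCc1ccccc1)C2 | intermediate
5 | 2,4,6-trihydroxybenzaldehyde | O=Cc1c(O)cc(O)cc1O | starting material
6 | 4,6-bis(benzyloxy)-2-hydroxybenzaldehyde | O=Cc1c(O)cc(OCc2ccccc2)cc1OCc1ccccc1 | intermediate
7 | 4-bromo-1,2-bis(benzyloxy)benzene | Brc1ccc(OCc2ccccc2)c(OCc2ccccc2)c1 | starting material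
8 | 2-chloro-N-methoxy-N-methylacetamide | ClCC(=O)N(C)OC | starting material
9 | [3,4-bis(benzyloxy)phenyl]magnesium bromide | Br[Mg]c1ccc(OCc2ccccc2)c(OCc2ccccc2)c1 | intermediate
10 | 1-[3,4-bis(benzyloxy)phenyl]-2-chloroethanone | ClCC(=O)c1ccc(OCc2ccccc2)c(OCc2ccccc2)c1 | intermediate
11 | (S)-1-[3,4-bis(benzyloxy)phenyl]-2-chloroethanol | O[C@@H](c1ccc(OCc2ccccc2)c(OCc2ccccc2)c1)CCl | intermediate
12 | 4,6-bis(benzyloxy)-2-{(1R)-1-[3,4-bis(benzyloxy)phenyl]-2-chloroethoxy}benzaldehyde | O=Cc1c(OCc2ccccc2)cc(OCc2ccccc2)cc1O[C@H](c1ccc(OCc2ccccc2)c(OCc2ccccc2)c1)CCl | intermediate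
13 | 8-lithio-3,5,7,3',4'-penta-O-benzylcatechin | [Li]c1c(OCc2ccccc2)cc(OCc2ccccc2)c2c1O[C@H](c1ccc(OCc3ccccc3)c(OCc3ccccc3)c1)[C@@H](OCc1ccccc1)C2 | intermediate
14 | {4,6-bis(benzyloxy)-2-[(1R)-1-(3,4-bis(benzyloxy)phenyl)-2-chloroethoxy]phenyl}(penta-O-benzylcatechin-8-yl)methanol, both carbinol epimers | OC(c1c(OCc2ccccc2)cc(OCc2ccccc2)cc1O[C@H](c1ccc(OCc2ccccc2)c(OCc2ccccc2)c1)CCl)c1c(OCc2ccccc2)cc(OCc2ccccc2)c2c1O[C@H](c1ccc(OCc3ccccc3)c(OCc3ccccc3)c1)[C@@H](OCc1ccccc1)C2 | intermediate
15 | {4,6-bis(benzyloxy)-2-[(1R)-1-(3,4-bis(benzyloxy)phenyl)-2-chloroethoxy]phenyl}(penta-O-benzylcatechin-8-yl)methanone | O=C(c1c(OCc2ccccc2)cc(OCc2ccccc2)cc1O[C@H](c1ccc(OCc2ccccc2)c(OCc2ccccc2)c1)CCl)c1c(OCc2ccccc2)cc(OCc2ccccc2)c2c1O[C@H](c1ccc(OCc3ccccc3)c(OCc3ccccc3)c1)[C@@H](OCc1ccccc1)C2 | intermediate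
16 | {4,6-bis(benzyloxy)-2-[(1R)-1-(3,4-bis(benzyloxy)phenyl)-2-iodoethoxy]phenyl}(penta-O-benzylcatechin-8-yl)methanone | O=C(c1c(OCc2ccccc2)cc(OCc2ccccc2)cc1O[C@H](c1ccc(OCc2ccccc2)c(OCc2ccccc2)c1)CI)c1c(OCc2ccccc2)cc(OCc2ccccc2)c2c1O[C@H](c1ccc(OCc3ccccc3)c(OCc3ccccc3)c1)[C@@H](OCc1ccccc1)C2 | intermediate
17 | (2S,4R)-5,7-bis(benzyloxy)-2-[3,4-bis(benzyloxy)phenyl]-4-(penta-O-benzylcatechin-8-yl)chroman-4-ol | c1ccccc1COc1cc(OCc2ccccc2)c2c(c1)O[C@H](c1ccc(OCc3ccccc3)c(OCc3ccccc3)c1)C[C@]2(O)c1c(OCc2ccccc2)cc(OCc2ccccc2)c2c1O[C@H](c1ccc(OCc3ccccc3)c(OCc3ccccc3)c1)[C@@H](OCc1ccccc1)C2 | intermediate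
18 | (2S,4S)-5,7-bis(benzyloxy)-2-[3,4-bis(benzyloxy)phenyl]-4-(penta-O-benzylcatechin-8-yl)chromane | c1ccccc1COc1cc(OCc2ccccc2)c2c(c1)O[C@H](c1ccc(OCc3ccccc3)c(OCc3ccccc3)c1)C[C@@H]2c1c(OCc2ccccc2)cc(OCc2ccccc2)c2c1O[C@H](c1ccc(OCc3ccccc3)c(OCc3ccccc3)c1)[C@@H](OCc1ccccc1)C2 | intermediate
19 | (2R,3S)-2-(3,4-dihydroxyphenyl)-8-[(2S,4S)-2-(3,4-dihydroxyphenyl)-5,7-dihydroxychroman-4-yl]chromane-3,5,7-triol | Oc1cc(O)c2c(c1)O[C@H](c1ccc(O)c(O)c1)C[C@@H]2c1c(O)cc(O)c2c1O[C@H](c1ccc(O)c(O)c1)[C@@H](O)C2 | target

## Step count and least certain steps

Total: 13 steps. Longest linear sequence: 9 steps (steps 1, 2, 3, 8–13 from 1, or equally steps 5, 6, 7, 8–13 from 7).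

**Step 11 (key step).** The most likely failure is loss of the O1–C2 ether by β-elimination, if C3 is reduced to a carbanion before it has bonded to C4. The aryloxide is a good leaving group, and the ketone is crowded by four ortho oxygens. Plain reduction of the ketone or of the iodide by hydrogen abstraction is the second risk.

**Step 7.** The most likely failure is partial loss of configuration at the future C2. The alkoxyphosphonium intermediate can ionise to a benzylic cation stabilised by the para-benzyloxy group of ring B, and the chelated, hindered phenol may react slowly.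

**Step 12.** The most likely failures are poor facial selectivity in hydride delivery to the crowded C4 cation, and acid-induced ionisation of the benzylic C2–O1 bond (epimerisation at C2) or of the C4–C8' bond. The fallback sets out from 17. Dehydration with catalytic pyridinium p-toluenesulfonate (toluene, molecular sieves) gives flav-3-ene F1. Hydrogenation over Pd(OH)2/C should add hydrogen to C3=C4 from the face opposite ring B, which places ring D cis to ring B, and remove the benzyl ethers in the same operation. It rejoins the route at 19.

**Step 4.** The most likely failure is over-alkylation to the tribenzyl ether together with C-benzylation of the phloroglucinol nucleus, giving mixtures. The fallback replaces starting material 5 by commercial 3,5-bis(benzyloxy)phenol F2. Magnesium-directed ortho-formylation (MgCl2, Et3N, paraformaldehyde, MeCN, reflux) gives 6 directly, where the route is rejoined.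

## Further compounds

F1 | step 12 | (2S)-5,7-bis(benzyloxy)-2-[3,4-bis(benzyloxy)phenyl]-4-(penta-O-benzylcatechin-8-yl)-2H-chromene | c1ccccc1COc1cc(OCc2ccccc2)c2c(c1)O[C@H](c1ccc(OCc3ccccc3)c(OCc3ccccc3)c1)C=C2c1c(OCc2ccccc2)cc(OCc2ccccc2)c2c1O[C@H](c1ccc(OCc3ccccc3)c(OCc3ccccc3)c1)[C@@H](OCc1ccccc1)C2
F2 | step 4 | 3,5-bis(benzyloxy)phenol | Oc1cc(OCc2ccccc2)cc(OCc2ccccc2)c1
A1 | alternative 1 | dimethyl 2,4,6-trihydroxyisophthalate carrying at C5 the C4 carbon with ring D and the silyl-protected C3–C2 chain | CC(C)(C)[Si](C)(C)O[C@@H](c1ccc(OCc2ccccc2)c(OCc2ccccc2)c1)C[C@@H](c1c(O)c(C(=O)OC)c(O)c(C(=O)OC)c1O)c1c(OCc2ccccc2)cc(OCc2ccccc2)c2c1O[C@H](c1ccc(OCc3ccccc3)c(OCc3ccccc3)c1)[C@@H](OCc1ccccc1)C2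
A2 | alternative 1 | dimethyl malonate substituted at its central carbon by the same C4 side chain | CC(C)(C)[Si](C)(C)O[C@@H](c1ccc(OCc2ccccc2)c(OCc2ccccc2)c1)C[C@@H](C(C(=O)OC)C(=O)OC)c1c(OCc2ccccc2)cc(OCc2ccccc2)c2c1O[C@H](c1ccc(OCc3ccccc3)c(OCc3ccccc3)c1)[C@@H](OCc1ccccc1)C2
A3 | alternative 1 | dimethyl 3-oxopentanedioate | COC(=O)CC(=O)CC(=O)OC
A4 | alternative 2 | nona-O-benzyl flav-2-ene (2,4-diaryl-4H-chromene) with the target configuration at C4 | c1ccccc1COc1cc(OCc2ccccc2)c2c(c1)OC(c1ccc(OCc3ccccc3)c(OCc3ccccc3)c1)=C[C@@H]2c1c(OCc2ccccc2)cc(OCc2ccccc2)c2c1O[C@H](c1ccc(OCc3ccccc3)c(OCc3ccccc3)c1)[C@@H](OCc1ccccc1)C2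
A5 | alternative 2 | (E)-1-[3,4-bis(benzyloxy)phenyl]-3-(penta-O-benzylcatechin-8-yl)prop-2-en-1-one | O=C(c1ccc(OCc2ccccc2)c(OCc2ccccc2)c1)/C=C/c1c(OCc2ccccc2)cc(OCc2ccccc2)c2c1O[C@H](c1ccc(OCc3ccccc3)c(OCc3ccccc3)c1)[C@@H](OCc1ccccc1)C2
A6 | alternative 2 | 3,5-bis(benzyloxy)phenol | Oc1cc(OCc2ccccc2)cc(OCc2ccccc2)c1
A7 | alternative 3 | nona-O-benzyl flav-3-ene (2,4-diaryl-2H-chromene) with the target configuration at C2 | c1ccccc1COc1cc(OCc2ccccc2)c2c(c1)O[C@H](c1ccc(OCc3ccccc3)c(OCc3ccccc3)c1)C=C2c1c(OCc2ccccc2)cc(OCc2ccccc2)c2c1O[C@H](c1ccc(OCc3ccccc3)c(OCc3ccccc3)c1)[C@@H](OCc1ccccc1)C2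
A8 | alternative 3 | 3,5-bis(benzyloxy)-2-[1-(penta-O-benzylcatechin-8-yl)ethenyl]phenol | C=C(c1c(O)cc(OCc2ccccc2)cc1OCc1ccccc1)c1c(OCc2ccccc2)cc(OCc2ccccc2)c2c1O[C@H](c1ccc(OCc3ccccc3)c(OCc3ccccc3)c1)[C@@H](OCc1ccccc1)C2
A9 | alternative 3 | 3,4-bis(benzyloxy)benzaldehyde | O=Cc1ccc(OCc2ccccc2)c(OCc2ccccc2)c1
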